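At the very start the flask holds starting material and no dissolved gas, under a held gas phase.

starting material 0.50 mM; gas phase 0.20 mM (held); time 30 s

    gas phase ⇌ dissolved gas, rate k1*(csat - [dissolved gas]) (k1 = 1.5 s⁻¹, csat = 0.20 mM)
    starting material + dissolved gas ⇌ target (K2 = 10000 L mol⁻¹, k2 = 230 L mol⁻¹ s⁻¹)
    starting material → side product (k3 = 0.029 s⁻¹)
    target ⇌ isomer of the product (K4 = 0.47, k4 = 0.048 s⁻¹)
    dissolved gas ⇌ dormant form (K5 = 13, k5 = 0.20 s⁻¹)

* how much target there is at 30 s, in percent of the starting material charged
* the change that raises the amount of target at 30 s, in percent of the starting material charged most ("none" if none brings more than 2 percentage points) (theta / gamma / none)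
* amount of target at 30 s, in percent of the starting material charged, after gamma

- theta: doubling the saturation concentration of gas phase, all else as stated
- gamma: doubling the transfer coefficient of step 1, all else as stated

Transfer could deliver up to 1800% of the charge by 30 s into a solution kept empty, so starting material is the limiting reagent, and its ledger is the one to keep. c(dissolved gas) climbs on a lag of 0.551 s, which is far shorter than the run, so one level can serve. That level is the transfer coefficient times the saturation concentration, divided by the transfer coefficient plus the drains to dormant form and to capture at the charged amount: 0.165 mM.

Capture is then pseudo-first-order at 0.0380 s⁻¹, against 0.029 s⁻¹ towards side product. The capture share, the part of forward-reacting starting material that enters target, is 56.7%.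

Target and isomer of the product equilibrate in 6.66 s, faster than the run, so they form one pool, 68.0% of it target. That pool returns to starting material at 0.0156 s⁻¹. Starting material therefore falls on two rates, 0.0768 s⁻¹ and then 0.00591 s⁻¹. The ledger at 30 s closes with the pool taking what remains of the charge:

| Entry | Share of charge |
|---|---|
| starting material | 20.1% |
| side product | 40.3% |
| target | 26.9% |
| isomer of the product | 12.7% |

Theta lifts the share to 72.4%, and gamma to 58.9%. Scaling the target entry by the share gives gains of 7.4 percentage points and 1.1 points, so theta is the pick.

The forecast stands higher than this reckoning, at 29% (25% to 33%) and 31% (27% to 35%) after gamma, and it also picks theta, since for gamma “it is already near saturation”.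

The flask gives 28.0% of target at 30 s, with 19.8% of starting material left and 40.8% as side product. Theta brings 12 points against 1.3 points for gamma, a larger gain than the scaled one. Carried to the gamma flask, the ratio of capture shares takes 28.0% to 29.1%, and that flask reads 29.3%.

Its constants were set for the occasion.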